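The disconnection on which everything rests cuts ring C of the 5,7-dihydroxychromone half at O1–C8a, C4–C4a and O1–C2. In that half, ring A carries O1 on C8a and the C4 carbonyl on the adjacent C4a, with the C5 oxygen next to C4a: the pattern a 3,5-dialkoxybenzyne accepts when a carboxylic acid inserts across it. One operation therefore joins a benzyl-protected ortho-silylaryl triflate to an arylpropiolic acid, moves the acyl group onto carbon and closes the pyranone. The acid already contains the complete diaryl ether with its methoxy group, a benzyl-masked phenol and a methyl ester, from which the 7-methoxychromone is built classically; both C3 hydroxyls are then installed together.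

Key step: step 6

Assumption: compounds 1, 7 and 15 are taken as catalogue compounds, and dimethyldioxirane is used as a freshly prepared acetone solution.

Step 1
Reactants: 1 3,5-bis(benzyloxy)phenol
Product: 2 2-bromo-3,5-bis(benzyloxy)phenol
Conditions: NBS (1.0 equiv), CH2Cl2, −78 °C
Reagents that add atoms: N-bromosuccinimide, O=C1CCC(=O)N1Br
Why: Electrophilic aromatic bromination in which the phenol hydrogen-bonds the reagent in a non-polar solvent at low temperature and so directs bromine to the ortho carbon C2, which is also less crowded than the carbon between the two benzyloxy groups, while one equivalent limits the reaction to monobromination.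

Step 2
Reactants: 2 2-bromo-3,5-bis(benzyloxy)phenol
Product: 5 3,5-bis(benzyloxy)-2-(trimethylsilyl)phenyl trifluoromethanesulfonate, via aryl trimethylsilyl ether 3 (not isolated), via lithium 2-silylphenoxide 4 (not isolated)
Conditions: HN(SiMe3)2, THF, 65 °C, then evaporate; n-BuLi, THF, −78 °C; Tf2O, −78 °C to rt
Reagents that add atoms: hexamethyldisilazane, C[Si](C)(C)N[Si](C)(C)C; trifluoromethanesulfonic anhydride, O=S(=O)(OS(=O)(=O)C(F)(F)F)C(F)(F)F
Why: O-Silylation is followed by bromine–lithium exchange and an anionic 1,3 oxygen-to-carbon silyl shift (retro-Brook rearrangement) that should outrun benzylic deprotonation at −78 °C, and the lithium phenoxide so formed is trapped by Tf2O as the ortho-silyl aryl triflate.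

Step 3
Reactants: 6 4-fluoro-3-methoxybenzaldehyde; 7 methyl 3-(benzyloxy)-4-hydroxybenzoate
Product: 8 methyl 3-(benzyloxy)-4-(4-formyl-2-methoxyphenoxy)benzoate
Conditions: K2CO3, DMF, 110 °C
Reagents that add atoms: none
Why: Nucleophilic aromatic substitution (SNAr) in which the para-formyl group stabilises the Meisenheimer adduct at the C–F carbon, the phenoxide of 7 is the only nucleophile present and the methyl ester is inert to anhydrous carbonate.

Step 4
Reactants: 8 methyl 3-(benzyloxy)-4-(4-formyl-2-methoxyphenoxy)benzoate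
Product: 9 methyl 3-(benzyloxy)-4-(4-ethynyl-2-methoxyphenoxy)benzoate
Conditions: dimethyl (1-diazo-2-oxopropyl)phosphonate, K2CO3, MeOH/THF, 0 °C to rt
Reagents that add atoms: dimethyl (1-diazo-2-oxopropyl)phosphonate, COP(=O)(OC)C(=[N+]=[N-])C(C)=O
Why: Seyferth–Gilbert homologation in the Ohira–Bestmann variant, in which methanolysis of the reagent gives the diazomethylphosphonate anion that olefinates the non-enolisable aldehyde and loses N2 with a 1,2-hydrogen shift to the terminal alkyne, the methyl ester being degenerate toward methoxide.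

Step 5
Reactants: 9 methyl 3-(benzyloxy)-4-(4-ethynyl-2-methoxyphenoxy)benzoate
Product: 10 3-{4-[2-(benzyloxy)-4-(methoxycarbonyl)phenoxy]-3-methoxyphenyl}prop-2-ynoic acid
Conditions: CO2 (1 atm), silver iodide AgI (2 mol %), Cs2CO3, DMF, 50 °C; then 1 M HCl, 0 °C
Reagents that add atoms: carbon dioxide, O=C=O
Why: Catalytic C–H carboxylation of a terminal alkyne, in which the silver acetylide formed with Cs2CO3 inserts CO2 to give the cesium propiolate under conditions that leave the methyl benzoate and the ethers untouched, and cold acidification avoids decarboxylation.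

Step 6
Reactants: 5 3,5-bis(benzyloxy)-2-(trimethylsilyl)phenyl trifluoromethanesulfonate; 10 3-{4-[2-(benzyloxy)-4-(methoxycarbonyl)phenoxy]-3-methoxyphenyl}prop-2-ynoic acid
Product: 13 methyl 3-(benzyloxy)-4-{4-[5,7-bis(benzyloxy)-4-oxo-4H-chromen-2-yl]-2-methoxyphenoxy}benzoate, via 3,5-bis(benzyloxy)benzyne 11 (not isolated), via ortho-hydroxyaryl ynone 12 (not isolated)
Conditions: 5 (1.5 equiv), CsF (4 equiv), THF, 120 °C, sealed tube
Reagents that add atoms: none
Why: Fluoride removes the silyl group of 5 and triflate leaves to give aryne 11, to which the cesium carboxylate of 10 adds through oxygen at the aryne carbon remote from the flanking benzyloxy group, placing the aryl anion between that group and the new ester oxygen. The anion attacks its own ester carbonyl through a four-membered transition state (anionic Fries-type acyl shift), forming C4–C4a and releasing the C8a phenoxide of ynone 12. That phenoxide closes ring C by 6-endo-dig oxa-Michael addition to the ynone (O1–C2) and C3 is protonated by the medium. The closest known reaction type is the insertion of arynes into the C–O bond of carboxylic acids to give ortho-hydroxyaryl ketones, which with alkynoic acids runs on to chromones. No stereocentre is created. The selectivities needed are oxygen attack at the distal aryne carbon, secured by the inductive pull of the adjacent benzyloxy group that distorts the aryne and stabilises the ortho carbanion, and 6-endo over 5-exo closure, secured by the polarisation of the ynone toward its beta carbon; the ester, the ethers and the second ring are spectators.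

Step 7
Reactants: 13 methyl 3-(benzyloxy)-4-{4-[5,7-bis(benzyloxy)-4-oxo-4H-chromen-2-yl]-2-methoxyphenoxy}benzoate
Product: 14 3-(benzyloxy)-4-{4-[5,7-bis(benzyloxy)-4-oxo-4H-chromen-2-yl]-2-methoxyphenoxy}benzoic acid
Conditions: LiOH·H2O, THF/MeOH/H2O, 40 °C; then 1 M HCl
Reagents that add atoms: lithium hydroxide, [Li+].[OH-]
Why: Saponification (acyl-oxygen cleavage) of an unhindered methyl benzoate with dilute hydroxide, which the benzyl ethers and the diaryl ether tolerate and after which any reversible opening of the chromone at C2 recloses on acidification.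

Step 8
Reactants: 15 1-(2,6-dihydroxy-4-methoxyphenyl)ethan-1-one
Product: 16 1-[2-(benzyloxy)-6-hydroxy-4-methoxyphenyl]ethan-1-one
Conditions: BnBr (1.05 equiv), K2CO3, acetone, reflux
Reagents that add atoms: benzyl bromide, BrCc1ccccc1
Why: Williamson etherification in which one of the two equivalent phenols is alkylated and the remaining hydroxyl, locked in a hydrogen bond to the acetyl carbonyl, resists a second alkylation.

Step 9
Reactants: 14 3-(benzyloxy)-4-{4-[5,7-bis(benzyloxy)-4-oxo-4H-chromen-2-yl]-2-methoxyphenoxy}benzoic acid; 16 1-[2-(benzyloxy)-6-hydroxy-4-methoxyphenyl]ethan-1-one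
Product: 17 2-acetyl-3-(benzyloxy)-5-methoxyphenyl 3-(benzyloxy)-4-{4-[5,7-bis(benzyloxy)-4-oxo-4H-chromen-2-yl]-2-methoxyphenoxy}benzoate
Conditions: EDC·HCl, DMAP, CH2Cl2, rt
Reagents that add atoms: none
Why: Steglich esterification in which the O-acylisourea of 14 is relayed by DMAP as an acylpyridinium ion to the phenol of 16, the only nucleophile present.

Step 10
Reactants: 17 2-acetyl-3-(benzyloxy)-5-methoxyphenyl 3-(benzyloxy)-4-{4-[5,7-bis(benzyloxy)-4-oxo-4H-chromen-2-yl]-2-methoxyphenoxy}benzoate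
Product: 19 5-(benzyloxy)-2-(3-(benzyloxy)-4-{4-[5,7-bis(benzyloxy)-4-oxo-4H-chromen-2-yl]-2-methoxyphenoxy}phenyl)-7-methoxy-4H-chromen-4-one, via 1,3-diketone 18 (not isolated)
Conditions: LiN(SiMe3)2 (3 equiv), THF, −78 to −10 °C; AcOH quench, evaporate; NaOAc, AcOH, 100 °C
Reagents that add atoms: none
Why: Baker–Venkataraman rearrangement followed by cyclodehydration, in which the lithium enolate of the acetyl group attacks the neighbouring aryl ester intramolecularly to give the 1,3-diketone and warm buffered acetic acid then closes the hemiketal and eliminates water to the second chromone without strong acid that could cleave the benzyl ethers.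

Step 11
Reactants: 19 5-(benzyloxy)-2-(3-(benzyloxy)-4-{4-[5,7-bis(benzyloxy)-4-oxo-4H-chromen-2-yl]-2-methoxyphenoxy}phenyl)-7-methoxy-4H-chromen-4-one
Product: 21 5-(benzyloxy)-2-(3-(benzyloxy)-4-{4-[5,7-bis(benzyloxy)-3-hydroxy-4-oxo-4H-chromen-2-yl]-2-methoxyphenoxy}phenyl)-3-hydroxy-7-methoxy-4H-chromen-4-one, via bis-epoxide 20 (not isolated)
Conditions: dimethyldioxirane (acetone solution, excess, in portions), CH2Cl2, 0 °C to rt; evaporate; TsOH·H2O (cat.), CH2Cl2, rt
Reagents that add atoms: dimethyldioxirane, CC1(C)OO1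
Why: Electrophilic epoxidation of both chromone C2=C3 bonds under neutral conditions, then acid-catalysed opening of each epoxide at C2 (oxocarbenium ion stabilised by O1 and the aryl group) with loss of H3 to give the 3-hydroxychromones, so the transient epoxide stereocentres are erased.

Step 12
Reactants: 21 5-(benzyloxy)-2-(3-(benzyloxy)-4-{4-[5,7-bis(benzyloxy)-3-hydroxy-4-oxo-4H-chromen-2-yl]-2-methoxyphenoxy}phenyl)-3-hydroxy-7-methoxy-4H-chromen-4-one
Product: 22 3,5-dihydroxy-2-(3-hydroxy-4-{2-methoxy-4-[3,5,7-trihydroxy-4-oxo-4H-chromen-2-yl]phenoxy}phenyl)-7-methoxy-4H-chromen-4-one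
Conditions: H2 (1 atm), 10% Pd/C, THF/MeOH, rt
Reagents that add atoms: none
Why: Heterogeneous hydrogenolysis of the four benzyl aryl ethers, under which the tetrasubstituted C2=C3 bonds, the vinylogous ester carbonyls, the diaryl ether and the two methyl ethers should be inert.

Compound list
1 | 3,5-bis(benzyloxy)phenol | Oc1cc(OCc2ccccc2)cc(OCc2ccccc2)c1 | starting material
2 | 2-bromo-3,5-bis(benzyloxy)phenol | Oc1cc(OCc2ccccc2)cc(OCc2ccccc2)c1Br | intermediate
3 | [2-bromo-3,5-bis(benzyloxy)phenoxy]trimethylsilane (not isolated) | C[Si](C)(C)Oc1cc(OCc2ccccc2)cc(OCc2ccccc2)c1Br | intermediate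
4 | lithium 3,5-bis(benzyloxy)-2-(trimethylsilyl)phenoxide (not isolated) | [Li+].[O-]c1cc(OCc2ccccc2)cc(OCc2ccccc2)c1[Si](C)(C)C | intermediate
5 | 3,5-bis(benzyloxy)-2-(trimethylsilyl)phenyl trifluoromethanesulfonate | C[Si](C)(C)c1c(OS(=O)(=O)C(F)(F)F)cc(OCc2ccccc2)cc1OCc1ccccc1 | intermediate
6 | 4-fluoro-3-methoxybenzaldehyde | COc1cc(C=O)ccc1F | starting material
7 | methyl 3-(benzyloxy)-4-hydroxybenzoate | COC(=O)c1ccc(O)c(OCc2ccccc2)c1 | starting material
8 | methyl 3-(benzyloxy)-4-(4-formyl-2-methoxyphenoxy)benzoate | COC(=O)c1ccc(Oc2ccc(C=O)cc2OC)c(OCc2ccccc2)c1 | intermediate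
9 | methyl 3-(benzyloxy)-4-(4-ethynyl-2-methoxyphenoxy)benzoate | COC(=O)c1ccc(Oc2ccc(C#C)cc2OC)c(OCc2ccccc2)c1 | intermediate
10 | 3-{4-[2-(benzyloxy)-4-(methoxycarbonyl)phenoxy]-3-methoxyphenyl}prop-2-ynoic acid | OC(=O)C#Cc1ccc(Oc2ccc(C(=O)OC)cc2OCc2ccccc2)c(OC)c1 | intermediate
11 | 3,5-bis(benzyloxy)benzyne (not isolated) | C1#CC(OCc2ccccc2)=CC(OCc2ccccc2)=C1 | intermediate
12 | methyl 3-(benzyloxy)-4-{4-[3-(2,4-bis(benzyloxy)-6-hydroxyphenyl)-3-oxoprop-1-yn-1-yl]-2-methoxyphenoxy}benzoate, present as its cesium phenoxide (not isolated) | COC(=O)c1ccc(Oc2ccc(C#CC(=O)c3c(O)cc(OCc4ccccc4)cc3OCc3ccccc3)cc2OC)c(OCc2ccccc2)c1 | intermediate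
13 | methyl 3-(benzyloxy)-4-{4-[5,7-bis(benzyloxy)-4-oxo-4H-chromen-2-yl]-2-methoxyphenoxy}benzoate | O=c1cc(-c2ccc(Oc3ccc(C(=O)OC)cc3OCc3ccccc3)c(OC)c2)oc2cc(OCc3ccccc3)cc(OCc3ccccc3)c12 | intermediate
14 | 3-(benzyloxy)-4-{4-[5,7-bis(benzyloxy)-4-oxo-4H-chromen-2-yl]-2-methoxyphenoxy}benzoic acid | O=c1cc(-c2ccc(Oc3ccc(C(=O)O)cc3OCc3ccccc3)c(OC)c2)oc2cc(OCc3ccccc3)cc(OCc3ccccc3)c12 | intermediate
15 | 1-(2,6-dihydroxy-4-methoxyphenyl)ethan-1-one | COc1cc(O)c(C(C)=O)c(O)c1 | starting material
16 | 1-[2-(benzyloxy)-6-hydroxy-4-methoxyphenyl]ethan-1-one | COc1cc(O)c(C(C)=O)c(OCc2ccccc2)c1 | intermediate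
17 | 2-acetyl-3-(benzyloxy)-5-methoxyphenyl 3-(benzyloxy)-4-{4-[5,7-bis(benzyloxy)-4-oxo-4H-chromen-2-yl]-2-methoxyphenoxy}benzoate | COc1cc(OC(=O)c2ccc(Oc3ccc(-c4cc(=O)c5c(OCc6ccccc6)cc(OCc6ccccc6)cc5o4)cc3OC)c(OCc3ccccc3)c2)c(C(C)=O)c(OCc2ccccc2)c1 | intermediate
18 | 1-[2-(benzyloxy)-6-hydroxy-4-methoxyphenyl]-3-(3-(benzyloxy)-4-{4-[5,7-bis(benzyloxy)-4-oxo-4H-chromen-2-yl]-2-methoxyphenoxy}phenyl)propane-1,3-dione (not isolated) | COc1cc(O)c(C(=O)CC(=O)c2ccc(Oc3ccc(-c4cc(=O)c5c(OCc6ccccc6)cc(OCc6ccccc6)cc5o4)cc3OC)c(OCc3ccccc3)c2)c(OCc2ccccc2)c1 | intermediate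
19 | 5-(benzyloxy)-2-(3-(benzyloxy)-4-{4-[5,7-bis(benzyloxy)-4-oxo-4H-chromen-2-yl]-2-methoxyphenoxy}phenyl)-7-methoxy-4H-chromen-4-one | COc1cc(OCc2ccccc2)c2c(=O)cc(-c3ccc(Oc4ccc(-c5cc(=O)c6c(OCc7ccccc7)cc(OCc7ccccc7)cc6o5)cc4OC)c(OCc4ccccc4)c3)oc2c1 | intermediate
20 | bis(2,3-epoxide) of 19, each oxirane cis-fused to its pyranone, mixture of diastereomers with no configuration assigned (not isolated) | COc1cc(OCc2ccccc2)c2c(c1)OC1(c3ccc(Oc4ccc(C56OC5C(=O)c5c(OCc7ccccc7)cc(OCc7ccccc7)cc5O6)cc4OC)c(OCc4ccccc4)c3)OC1C2=O | intermediate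
21 | 5-(benzyloxy)-2-(3-(benzyloxy)-4-{4-[5,7-bis(benzyloxy)-3-hydroxy-4-oxo-4H-chromen-2-yl]-2-methoxyphenoxy}phenyl)-3-hydroxy-7-methoxy-4H-chromen-4-one | COc1cc(OCc2ccccc2)c2c(=O)c(O)c(-c3ccc(Oc4ccc(-c5oc6cc(OCc7ccccc7)cc(OCc7ccccc7)c6c(=O)c5O)cc4OC)c(OCc4ccccc4)c3)oc2c1 | intermediate
22 | 3,5-dihydroxy-2-(3-hydroxy-4-{2-methoxy-4-[3,5,7-trihydroxy-4-oxo-4H-chromen-2-yl]phenoxy}phenyl)-7-methoxy-4H-chromen-4-one (achiral) | COc1cc(O)c2c(=O)c(O)c(-c3ccc(Oc4ccc(-c5oc6cc(O)cc(O)c6c(=O)c5O)cc4OC)c(O)c3)oc2c1 | target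

Total step count: 12.
Longest linear sequence: 9 steps (steps 3, 4, 5, 6, 7, 9, 10, 11, 12, from 6 and 7).

Steps most likely to fail

Step 6. The aryl anion may be protonated before the acyl shift, so that only O-arylation to the aryl propiolate occurs; the propiolate may lose CO2 at the reaction temperature; or the phenoxide may close 5-exo to an aurone. The fallback sets out from aldehyde 8 and builds ring C by condensation chemistry. Claisen–Schmidt condensation of 8 with 1-[2,4-bis(benzyloxy)-6-hydroxyphenyl]ethan-1-one F1 (aqueous KOH, EtOH/THF, rt), which also saponifies the methyl ester, should give 3-(benzyloxy)-4-{4-[(1E)-3-(2,4-bis(benzyloxy)-6-hydroxyphenyl)-3-oxoprop-1-en-1-yl]-2-methoxyphenoxy}benzoic acid F2. Oxidative cyclisation of the chalcone with catalytic I2 in DMSO at 120 °C should then give acid 14, where the route is rejoined at step 9.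

Step 11. One of the two enone bonds may remain unoxidised, or the long exposure to the oxidant may attack benzylic C–H bonds. The fallback sets out from 19 and replaces electrophilic oxidation by deprotonation. Treatment with LiN(i-Pr)2 in THF at −78 °C removes both C3 hydrogens, and B(OMe)3 traps the dianion as 5-(benzyloxy)-2-(3-(benzyloxy)-4-{4-[5,7-bis(benzyloxy)-3-(dimethoxyboranyl)-4-oxo-4H-chromen-2-yl]-2-methoxyphenoxy}phenyl)-3-(dimethoxyboranyl)-7-methoxy-4H-chromen-4-one F3 (used without isolation). Oxidation with H2O2/AcOH should give 21, and the route is rejoined at step 12.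

Step 1. Bromine may enter para to the hydroxyl, between the two benzyloxy groups, or twice, which would later place silicon on the wrong carbon. The fallback sets out from 1 and uses carbamate-directed ortho-metalation instead of halogenation. Addition of 1 to isopropyl isocyanate (Et3N cat., CH2Cl2) gives 3,5-bis(benzyloxy)phenyl isopropylcarbamate F4. In situ N-silylation (t-BuMe2SiOTf, TMEDA), lithiation with n-BuLi/TMEDA at −78 °C at the carbon flanked by the carbamate and a benzyloxy group, and a Me3SiCl quench give 3,5-bis(benzyloxy)-2-(trimethylsilyl)phenyl isopropylcarbamate F5. DBU/Et2NH in MeCN at 40 °C releases 3,5-bis(benzyloxy)-2-(trimethylsilyl)phenol F6 (used without isolation), which PhN(Tf)2 converts in the same flask to triflate 5, where the route is rejoined at step 6.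

Further compounds
F1 | step 6 | 1-[2,4-bis(benzyloxy)-6-hydroxyphenyl]ethan-1-one | CC(=O)c1c(O)cc(OCc2ccccc2)cc1OCc1ccccc1
F2 | step 6 | 3-(benzyloxy)-4-{4-[(1E)-3-(2,4-bis(benzyloxy)-6-hydroxyphenyl)-3-oxoprop-1-en-1-yl]-2-methoxyphenoxy}benzoic acid | OC(=O)c1ccc(Oc2ccc(/C=C/C(=O)c3c(O)cc(OCc4ccccc4)cc3OCc3ccccc3)cc2OC)c(OCc2ccccc2)c1
F3 | step 11 | 5-(benzyloxy)-2-(3-(benzyloxy)-4-{4-[5,7-bis(benzyloxy)-3-(dimethoxyboranyl)-4-oxo-4H-chromen-2-yl]-2-methoxyphenoxy}phenyl)-3-(dimethoxyboranyl)-7-methoxy-4H-chromen-4-one | COc1cc(OCc2ccccc2)c2c(=O)c(B(OC)OC)c(-c3ccc(Oc4ccc(-c5oc6cc(OCc7ccccc7)cc(OCc7ccccc7)c6c(=O)c5B(OC)OC)cc4OC)c(OCc4ccccc4)c3)oc2c1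
F4 | step 1 | 3,5-bis(benzyloxy)phenyl isopropylcarbamate | CC(C)NC(=O)Oc1cc(OCc2ccccc2)cc(OCc2ccccc2)c1
F5 | step 1 | 3,5-bis(benzyloxy)-2-(trimethylsilyl)phenyl isopropylcarbamate | CC(C)NC(=O)Oc1cc(OCc2ccccc2)cc(OCc2ccccc2)c1[Si](C)(C)C
F6 | step 1 | 3,5-bis(benzyloxy)-2-(trimethylsilyl)phenol | Oc1cc(OCc2ccccc2)cc(OCc2ccccc2)c1[Si](C)(C)C
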